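## Retrosynthetic overview

1. The target comes from its triacetate by global deacetylation. Ring labels: coumarin A/B, central resorcinol ring C, benzofuran D/E, aroyl ring F.
2. Key disconnection: the furan O1–C2 bond, made together with the C3–acyl bond. This leads back to a 2-alkynylphenol and a salicylaldehyde, joined by dehydrogenative oxyacylation of the alkyne.
3. The diarylalkyne comes from a Sonogashira coupling of an iodinated 3-arylcoumarin triacetate with 4-ethynylresorcinol.
4. The coumarin pyranone (lactone C–O and C3=C4) comes from a Perkin–Oglialoro condensation of the same salicylaldehyde with 5-iodo-2,4-dihydroxyphenylacetic acid. This step also installs the acetates.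
5. The salicylaldehyde, used twice, comes from 2,4-dihydroxybenzaldehyde by O-prenylation and aromatic Claisen shift. Ring order: pyranone first, furan last.

Assumption: the SMILES contains no stereocentre, no stereogenic double bond and no configurationally stable biaryl axis. The target is therefore achiral and no enantiocontrol is needed.

## Route

Step 1
Reactants: 1 2,4-dihydroxybenzaldehyde; 2 prenyl bromide
Product: 3 2-hydroxy-4-(3-methylbut-2-enyloxy)benzaldehyde
Conditions: K2CO3 (1.05 equiv), acetone, 56 °C, 12 h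
Reagents that add atoms: prenyl bromide 2, CC(C)=CCBr
Why: Williamson ether synthesis; the 4-OH is the more acidic phenol and the 2-OH is tied up in a hydrogen bond to the aldehyde, so mono-alkylation occurs at O-4.

Step 2
Reactants: 3 2-hydroxy-4-(3-methylbut-2-enyloxy)benzaldehyde
Product: 6 2,4-dihydroxy-5-(2-methylbut-3-en-2-yl)benzaldehyde, via 2-O-TMS prenyl ether 4 (not isolated), via bis-TMS Claisen product 5 (not isolated)
Conditions: N,O-bis(trimethylsilyl)acetamide (2.5 equiv), PhNEt2, 185 °C, sealed tube, 8 h; then 1 M HCl, THF, rt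
Reagents that add atoms: none
Why: Aromatic Claisen rearrangement ([3,3] shift with allyl inversion gives the 1,1-dimethylallyl group); in situ silylation of the chelated 2-OH removes the bond fixation that would steer migration to C3 and adds bulk there, so the shift goes to C5, and silylation of the new phenol suppresses abnormal Claisen and cyclisation side reactions; no stereocentre is formed.

Step 3
Reactants: 7 2-(2,4-dihydroxyphenyl)acetic acid
Product: 8 2-(2,4-dihydroxy-5-iodophenyl)acetic acid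
Conditions: ICl (1.0 equiv), Et2O, 0 °C to rt
Reagents that add atoms: iodine monochloride, ClI
Why: Electrophilic aromatic iodination; under non-basic conditions resorcinols are iodinated at the open position para to one OH and ortho to the other (C5), not at the crowded C3 between the two oxygens.

Step 4
Reactants: 8 2-(2,4-dihydroxy-5-iodophenyl)acetic acid; 6 2,4-dihydroxy-5-(2-methylbut-3-en-2-yl)benzaldehyde
Product: 9 3-(2,4-diacetoxy-5-iodophenyl)-6-(2-methylbut-3-en-2-yl)-2-oxo-2H-chromen-7-yl acetate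
Conditions: Ac2O (10 equiv), Et3N (4 equiv), 100 °C, 6 h
Reagents that add atoms: acetic anhydride, CC(=O)OC(C)=O
Why: Perkin–Oglialoro condensation; the arylacetic mixed anhydride condenses with the aldehyde, the salicyl oxygen closes the lactone C–O bond, and the three remaining phenols are acetylated in the same flask, which blocks the ring C oxygen ortho to iodine for step 7.

Step 5
Reactants: 10 4-iodobenzene-1,3-diol; 11 trimethylsilylacetylene
Product: 13 4-ethynylbenzene-1,3-diol, via TMS-alkyne 12 (not isolated)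
Conditions: PdCl2(PPh3)2 (2 mol%), CuI (4 mol%), Et3N, THF, rt, argon; then MeOH, K2CO3 (3 equiv), 0 °C to rt, argon; used promptly
Reagents that add atoms: trimethylsilylacetylene 11, C#C[Si](C)(C)C
Why: Sonogashira coupling of an electron-rich aryl iodide at room temperature, where the 2-alkynylphenol does not cyclise, followed by methanolytic C–Si cleavage in the same flask.

Step 6
Reactants: 9 3-(2,4-diacetoxy-5-iodophenyl)-6-(2-methylbut-3-en-2-yl)-2-oxo-2H-chromen-7-yl acetate; 13 4-ethynylbenzene-1,3-diol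
Product: 14 3-{2,4-diacetoxy-5-[(2,4-dihydroxyphenyl)ethynyl]phenyl}-6-(2-methylbut-3-en-2-yl)-2-oxo-2H-chromen-7-yl acetate
Conditions: PdCl2(PPh3)2 (3 mol%), CuI (5 mol%), iPr2NEt (2 equiv), degassed THF, rt, 4–8 h
Reagents that add atoms: none
Why: Sonogashira coupling; the acetoxy-substituted aryl iodide adds to zerovalent palladium at room temperature, and the non-nucleophilic amine with a short reaction time keeps the acetates in place and the alkynylphenol uncyclised.

Step 7
Reactants: 14 3-{2,4-diacetoxy-5-[(2,4-dihydroxyphenyl)ethynyl]phenyl}-6-(2-methylbut-3-en-2-yl)-2-oxo-2H-chromen-7-yl acetate; 6 2,4-dihydroxy-5-(2-methylbut-3-en-2-yl)benzaldehyde (1.5 equiv)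
Product: 15 3-{2,4-diacetoxy-5-[3-(2,4-dihydroxy-5-(2-methylbut-3-en-2-yl)benzoyl)-6-hydroxybenzofuran-2-yl]phenyl}-6-(2-methylbut-3-en-2-yl)-2-oxo-2H-chromen-7-yl acetate
Conditions: [Cp*Rh(MeCN)3](SbF6)2 (5 mol%), Cu(OAc)2 (2.1 equiv), 4 Å molecular sieves, t-AmOH, 60 °C, argon; 14 added over 4 h
Reagents that add atoms: none
Why: Proposed new method: dehydrogenative oxyacylation of an alkyne, in which phenoxide-directed formyl C–H metalation of 6 by cationic Cp*Rh (trivalent rhodium) gives the five-membered acyl-rhodacycle known from salicylaldehyde/alkyne annulations, the π-bound alkyne of 14 is attacked 5-endo-dig by its own free ortho-phenol (the ortho oxygen on ring C is an acetate, so only the O1–C2 bond of the target can form), C3–acyl reductive elimination releases 15, and monovalent rhodium is re-oxidised by Cu(OAc)2; the closest known reaction types are the palladium-catalysed carbonylative cyclisation of 2-alkynylphenols with aryl iodides and CO (aroyl-metal-triggered oxycyclisation) and the rhodium/copper oxidative annulation of salicylaldehydes with internal alkynes to chromones.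

Step 8
Reactants: 15 3-{2,4-diacetoxy-5-[3-(2,4-dihydroxy-5-(2-methylbut-3-en-2-yl)benzoyl)-6-hydroxybenzofuran-2-yl]phenyl}-6-(2-methylbut-3-en-2-yl)-2-oxo-2H-chromen-7-yl acetate
Product: 16 3-{5-[3-(2,4-dihydroxy-5-(2-methylbut-3-en-2-yl)benzoyl)-6-hydroxybenzofuran-2-yl]-2,4-dihydroxyphenyl}-7-hydroxy-6-(2-methylbut-3-en-2-yl)-2H-chromen-2-one
Conditions: K2CO3 (0.5 equiv), degassed MeOH/THF, 0 °C to rt, argon; then aq. citric acid
Reagents that add atoms: none
Why: Base-catalysed transesterification (Zemplén-type deacetylation) of three aryl acetates; any opened coumarin recloses on acidification, and the non-acidic conditions spare the 1,1-dimethylallyl phenols.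

## Compound list

1 | 2,4-dihydroxybenzaldehyde | O=Cc1ccc(O)cc1O | starting material
2 | prenyl bromide (1-bromo-3-methylbut-2-ene) | CC(C)=CCBr | starting material
3 | 2-hydroxy-4-(3-methylbut-2-enyloxy)benzaldehyde | CC(C)=CCOc1ccc(C=O)c(O)c1 | intermediate
4 | 4-(3-methylbut-2-enyloxy)-2-(trimethylsilyloxy)benzaldehyde | CC(C)=CCOc1ccc(C=O)c(O[Si](C)(C)C)c1 | intermediate
5 | 5-(2-methylbut-3-en-2-yl)-2,4-bis(trimethylsilyloxy)benzaldehyde | C=CC(C)(C)c1cc(C=O)c(O[Si](C)(C)C)cc1O[Si](C)(C)C | intermediate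
6 | 2,4-dihydroxy-5-(2-methylbut-3-en-2-yl)benzaldehyde | C=CC(C)(C)c1cc(C=O)c(O)cc1O | intermediate
7 | 2-(2,4-dihydroxyphenyl)acetic acid | OC(=O)Cc1ccc(O)cc1O | starting material
8 | 2-(2,4-dihydroxy-5-iodophenyl)acetic acid | OC(=O)Cc1cc(I)c(O)cc1O | intermediate
9 | 3-(2,4-diacetoxy-5-iodophenyl)-6-(2-methylbut-3-en-2-yl)-2-oxo-2H-chromen-7-yl acetate | C=CC(C)(C)c1cc2cc(-c3cc(I)c(OC(C)=O)cc3OC(C)=O)c(=O)oc2cc1OC(C)=O | intermediate
10 | 4-iodobenzene-1,3-diol (4-iodoresorcinol) | Oc1ccc(I)c(O)c1 | starting material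
11 | trimethylsilylacetylene | C#C[Si](C)(C)C | starting material
12 | 4-[(trimethylsilyl)ethynyl]benzene-1,3-diol | C[Si](C)(C)C#Cc1ccc(O)cc1O | intermediate
13 | 4-ethynylbenzene-1,3-diol | C#Cc1ccc(O)cc1O | intermediate
14 | 3-{2,4-diacetoxy-5-[(2,4-dihydroxyphenyl)ethynyl]phenyl}-6-(2-methylbut-3-en-2-yl)-2-oxo-2H-chromen-7-yl acetate | C=CC(C)(C)c1cc2cc(-c3cc(C#Cc4ccc(O)cc4O)c(OC(C)=O)cc3OC(C)=O)c(=O)oc2cc1OC(C)=O | intermediate
15 | 3-{2,4-diacetoxy-5-[3-(2,4-dihydroxy-5-(2-methylbut-3-en-2-yl)benzoyl)-6-hydroxybenzofuran-2-yl]phenyl}-6-(2-methylbut-3-en-2-yl)-2-oxo-2H-chromen-7-yl acetate | C=CC(C)(C)c1cc(C(=O)c2c(-c3cc(-c4cc5cc(C(C)(C)C=C)c(OC(C)=O)cc5oc4=O)c(OC(C)=O)cc3OC(C)=O)oc3cc(O)ccc23)c(O)cc1O | intermediate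
16 | CNP0319672.0 (achiral), name as under step 8 | C=CC(C)(C)c1cc(C(=O)c2c(-c3cc(-c4cc5cc(C(C)(C)C=C)c(O)cc5oc4=O)c(O)cc3O)oc3cc(O)ccc23)c(O)cc1O | target

## Step count and risks

Total step count: 8. Longest linear sequence: 6 (steps 1, 2, 4, 6, 7, 8).

**Risk 1, step 7 (the proposed new reaction).**
- Failure modes:
  - Plain cycloisomerisation of 14 without acyl transfer.
  - Acyl insertion with chromone-type ring closure.
  - Copper-mediated phenol oxidation.
  - Acetyl migration onto the free phenols, which would erase the regiocontrol.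
- Fallback: this uses known chemistry only, sets out from 14 and 6, and returns at 15. AuCl(PPh3)/AgOTf-catalysed 5-endo-dig cycloisomerisation of 14 (CH2Cl2, rt) gives the 2-arylbenzofuran-6-ol triacetate F1. TBSCl/imidazole then gives its 6-O-TBS ether F2, and NIS in MeCN iodinates the nucleophilic C3 to give the 3-iodobenzofuran F3. In parallel, 6 is silylated (TBSCl, imidazole, DMF) to the bis-TBS aldehyde F4. Nozaki–Hiyama–Kishi coupling of F3 and F4 (CrCl2, 2 mol% NiCl2, DMF, rt) tolerates the acetates and the lactone and gives the racemic diaryl carbinol F5. Dess–Martin periodinane removes that stereocentre and gives the tris-TBS ketone F6. TBAF buffered with AcOH (THF, 0 °C) removes the three silyl groups to give 15.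

**Risk 2, step 2 (Claisen regiochemistry and loss of the prenyl group at 185 °C).**
- Failure modes: migration to C3, or thermal deprenylation.
- Fallback: this sets out from 1 and returns at 6, replacing the sigmatropic shift with a cross-coupling whose position is fixed by a halogen. Bromination of 1 (Br2, AcOH, rt) gives 5-bromo-2,4-dihydroxybenzaldehyde F7. A ligand-controlled γ-selective Suzuki–Miyaura coupling with prenylboronic acid pinacol ester then attaches the tertiary allyl terminus at C5 and gives 6. Conditions are Pd(OAc)2 with a γ-selective biaryl monophosphine, aq. K3PO4, THF, 40–70 °C.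

**Risk 3, step 6 (premature Pd/Cu-induced cyclisation of 14, acetyl scrambling between aryl acetates and free phenols, and the sensitivity of 13).**
- Fallback: this sets out from 13 and returns at 14, and carries the nucleophilic phenols through the coupling in masked form. TBSCl/imidazole (DMF) converts 13 into 4-ethynyl-1,3-bis(tert-butyldimethylsilyloxy)benzene F8. Sonogashira coupling with 9 under the step 6 conditions gives the bis-TBS diarylalkyne F9, which can neither cyclise nor accept acetyl groups. TBAF/AcOH (THF, 0 °C) releases 14 directly before step 7.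

## Further compounds

F1 | step 7 | 3-[2,4-diacetoxy-5-(6-hydroxybenzofuran-2-yl)phenyl]-6-(2-methylbut-3-en-2-yl)-2-oxo-2H-chromen-7-yl acetate | C=CC(C)(C)c1cc2cc(-c3cc(-c4cc5ccc(O)cc5o4)c(OC(C)=O)cc3OC(C)=O)c(=O)oc2cc1OC(C)=O
F2 | step 7 | 3-{2,4-diacetoxy-5-[6-(tert-butyldimethylsilyloxy)benzofuran-2-yl]phenyl}-6-(2-methylbut-3-en-2-yl)-2-oxo-2H-chromen-7-yl acetate | C=CC(C)(C)c1cc2cc(-c3cc(-c4cc5ccc(O[Si](C)(C)C(C)(C)C)cc5o4)c(OC(C)=O)cc3OC(C)=O)c(=O)oc2cc1OC(C)=O
F3 | step 7 | 3-{2,4-diacetoxy-5-[6-(tert-butyldimethylsilyloxy)-3-iodobenzofuran-2-yl]phenyl}-6-(2-methylbut-3-en-2-yl)-2-oxo-2H-chromen-7-yl acetate | C=CC(C)(C)c1cc2cc(-c3cc(-c4oc5cc(O[Si](C)(C)C(C)(C)C)ccc5c4I)c(OC(C)=O)cc3OC(C)=O)c(=O)oc2cc1OC(C)=O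
F4 | step 7 | 2,4-bis(tert-butyldimethylsilyloxy)-5-(2-methylbut-3-en-2-yl)benzaldehyde | C=CC(C)(C)c1cc(C=O)c(O[Si](C)(C)C(C)(C)C)cc1O[Si](C)(C)C(C)(C)C
F5 | step 7 | racemic carbinol: tris-TBS, triacetate analogue of 15 with CH(OH) in place of the ketone | C=CC(C)(C)c1cc(C(O)c2c(-c3cc(-c4cc5cc(C(C)(C)C=C)c(OC(C)=O)cc5oc4=O)c(OC(C)=O)cc3OC(C)=O)oc3cc(O[Si](C)(C)C(C)(C)C)ccc23)c(O[Si](C)(C)C(C)(C)C)cc1O[Si](C)(C)C(C)(C)C
F6 | step 7 | tris-TBS ether of 15 | C=CC(C)(C)c1cc(C(=O)c2c(-c3cc(-c4cc5cc(C(C)(C)C=C)c(OC(C)=O)cc5oc4=O)c(OC(C)=O)cc3OC(C)=O)oc3cc(O[Si](C)(C)C(C)(C)C)ccc23)c(O[Si](C)(C)C(C)(C)C)cc1O[Si](C)(C)C(C)(C)C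
F7 | step 2 | 5-bromo-2,4-dihydroxybenzaldehyde | O=Cc1cc(Br)c(O)cc1O
F8 | step 6 | 4-ethynyl-1,3-bis(tert-butyldimethylsilyloxy)benzene | C#Cc1ccc(O[Si](C)(C)C(C)(C)C)cc1O[Si](C)(C)C(C)(C)C
F9 | step 6 | bis-TBS ether of 14 | C=CC(C)(C)c1cc2cc(-c3cc(C#Cc4ccc(O[Si](C)(C)C(C)(C)C)cc4O[Si](C)(C)C(C)(C)C)c(OC(C)=O)cc3OC(C)=O)c(=O)oc2cc1OC(C)=O
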